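## Structural features

GA55 (29) is a C19 gibberellin. Ring A (cyclohexane) is trans-fused to ring B (cyclopentane), ring B is fused through C8–C9 to the bicyclo[3.2.1]octane of rings C and D, and a γ-lactone links C4 (through C19) to the oxygen on C10 across the α-face of ring A. Quaternary C8 is common to rings B, C and D. The other bridgehead, C13, carries a tertiary hydroxyl next to the exocyclic 16-methylene.

There are nine stereocentres. Eight are contiguous (C1, C10, C5, C4, C3 on ring A; C6, C8, C9 on ring B) and include two quaternary carbons (C4, C8) and the tertiary lactone carbon C10. The hydroxyls on C1 and C3 are both β and axial, syn to each other and anti to the lactone bridge.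

Three elements are fragile:
- the allylic tertiary 13-ol with the 16-ene (skeletal rearrangement of rings C/D in acid, α-ketol shift at the 16-ketone stage);
- the β-hydroxy lactone at C3/C4 (retro-aldol epimerisation of C3 in base);
- C6, which is epimerisable while C7 is an ester.

The real difficulty is the bridged B/C/D core around C8 as one enantiomer, and then the oxygen pattern of ring A (1β-OH, 3β-OH, 10α-O) around quaternary C4.

The key step uses one feature. The seven-membered circuit C8–C9–C11–C12–C13–C16–C15, bridged by C14, is the Cope product of a cis-divinylcyclopropane (C8, C9, C15) built on the cyclopentadiene C8/C15/C16/C13/C14. A carbenoid at C9, held to C8 by the chain C10–C5–C6, therefore closes ring B on the way in and ring C on the way out.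

## Logic of the disconnections

**29 → 28 → 27.** Only the O–CH3 bond of the C7 ester and the O–Si bond at C13 are cut. They go last because the free 13-ol beside the 16-methylene does not tolerate acid and the 3β-hydroxy lactone does not tolerate hydroxide. The gain is a neutral, soluble ester through all earlier steps. The demand is a demethylation by alkyl–oxygen cleavage and a buffered desilylation.

**27 → 26 → 25.** The C16=C17 bond is cut back to the 16-ketone of 26, and that to the ketal of 25. C17 comes late because an exocyclic alkene would not survive the hydrogenation and ozonolysis used earlier, and C16 must stay inert while C10 and C3 are carbonyl groups. The demand is a methylenation that is not basic.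

**25 → 23 (by way of 24).** The C1–C2 bond is cut (aldol) and the C3 carbinol is traced to a ketone. Ring A opens to a methyl ketone on C4 and an aldehyde on C10; two stereocentres (C1, C3) disappear and both ring A hydroxyls come from one β-hydroxy ketone. The demand is addition with the aldehyde oxygen anti to the C10–O bond (1β) and hydride delivery to C3 from the α-side (3β).

**23 → 22 → 21.** The C1 aldehyde is traced to a vinyl group, and the C3–C4 bond is cut (acylation of the C4 lactone enolate). Quaternary C4 becomes an enolisable methine whose configuration no longer matters. The demand is entry of the acyl group on the lactone face that carries C1 (anti to C6), and removal of the lactone α-hydrogen in preference to the C6 ester hydrogen.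

**21 → 20.** The C4–C5 bond is cut, which opens the lactone to a propanoate of the C10 alcohol and restores a C5=C6 enoate. This cut accounts for C5 and C6 together: the nucleophile hangs from the α-oxygen on C10 and can only reach the α-face of C5. The demand is that conjugate addition outruns Claisen rearrangement of the allylic ester enolate, and that C6 settles as the ester trans to C4.

**20 → 18 (by way of 19).** The C10–C1 bond and the O–C19 acyl bond are cut, leaving the C10 ketone. C1, C4, C18 and C19 leave as a vinyl nucleophile and a propanoyl group. The demand is 1,2-addition, from the β-face, to a ketone that is part of a doubly activated ene-dicarbonyl unit.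

**18 → 16 → 15.** The C5=C6 bond is traced to the saturated keto ester, and the single C7 ester to the gem-diester. The diester is the form in which C6 passes the key step: no acidic hydrogen, and a quaternary centre that favours ring closure. The demand is dehydrogenation towards C5–C6 and not back towards C9–C11.

**15 → 14 → 13.** H9 and H11 are removed (C9=C11 enone) and the ketal is traced to the C16 silyl enol ether. The ketal must be made while C10 is still deactivated as an enone. The demand on C9 (H β, B/C cis) is left to thermodynamic control.

**13 → 11 (by way of 12).** C8–C9 and C12–C13 are cut. Rings B and C and both core stereocentres fall away, leaving an achiral, monocyclic vinyl diazo ketone tethered through C6 to a 1,2-bis(silyloxy)cyclopentadiene. The demand is catalyst control of the face of C8=C15, and a diene that is one compound. For that reason both oxygens carry the same silyl group: a cyclopentadiene moves its CH2 group round the ring by 1,5-hydrogen shifts, so two different silyl groups would give two regioisomeric precursors and products with the silyl groups exchanged. With identical groups the shift is degenerate.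

**11 → 9 → 8.** The C9=N2 unit is traced to the methylene of an allyl ketone, and the C9–C10 bond is cut between an allyl nucleophile and an N-methoxy-N-methylamide. The diene is made before the diazo group, so that it can equilibrate to its stable isomer and mask the enone carbonyl during the organometallic step. The demand is diazo transfer without a strong base, because the ring CH2 of the cyclopentadiene is itself acidic and would accept a diazo group.

**8 → 7 → 6.** The two O–Si bonds and the C13–O bond are cut, leaving a plain 3-substituted cyclopentenone. The demand is kinetic enolisation at the α′-carbon, not the γ-carbon.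

**6 → 5 + 2; 5 → 3 + 4; 2 → 1.** The C6–C8 bond (vinylic substitution) and the C6–C5 bond (malonate alkylation) are cut down to three commercial compounds. The amide arm replaces a longer allyl/ozonolysis/allylation/oxidation sequence.

## Other disconnections considered

**Alternative 1:** ring B contraction of a chiral-pool kaurane.
- **Cut and key step.** The C6–C8 bond is cut. 29 is traced through its 1,3-bis-silyl ether A3 to the six-membered ring B diazo ketone A2 (diazo on C6, ketone C7 between C6 and C8), and A2 to steviol A1. Forward, irradiation of A2 in aqueous solvent should trigger a Wolff rearrangement in which C8 migrates from C7 to C6, and the ketene is hydrated to the C7 acid of A3.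
- **In favour.** A1 supplies rings C and D with C8, C9 and C13, the 13-hydroxyl and the 16-methylene in the correct absolute configuration with no asymmetric step. On this point it is better than the chosen plan. The contraction also delivers C7 directly as the acid, which is better than carrying a diester and removing one ester.
- **Against.** A1 keeps the C20 methyl, which must be excised and replaced by the 19,10-lactone. Ring A has no oxygen at C1 or C3, so two unactivated methylenes must be hydroxylated with defined configuration. C6 and C7 must be oxidised in the presence of the acid-labile allylic 13-ol. The photolysis comes at the very end on a substrate carrying every sensitive group, and C6 is set by an uncontrolled ketene hydration.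
- **Comparison.** On structure, the chiral pool solves the B/C/D core that the chosen plan must build, but not ring A. On mechanism, the 1,2-shift is as dependable as the carbenoid cascade. On step economy, what is saved on rings C/D would probably be spent on C20 excision and on C–H oxidation at C1 and C3, which the chosen plan avoids by building ring A with its oxygens in place.

**Alternative 2:** Diels–Alder assembly of ring C on a cyclopentenone.
- **Cut and key step.** C8–C14 and C9–C11 are cut. Forward, the 3-propargyl cyclopentenone A4 (with the C6 silyloxymethyl group) and 2-(trimethylsilyloxy)buta-1,3-diene A5 should combine under an alkylaluminium chloride Lewis acid to give the cis-hydrindanone silyl enol ether A6.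
- **In favour.** The route is convergent and uses cheap reagents. The regiochemistry is the normal one for a 2-siloxy diene, and the C6 substituent should steer the diene to the opposite face, so C8 and C9 are set together with H9 cis to C15. The propargyl group and the masked C13 ketone of A6 are placed for a ketyl–alkyne closure of ring D, which would create the 13-hydroxyl and the 16-methylene in one operation. On the C/D functionality this is better than the chosen plan, which needs a ketal and a late methylenation. C9 is set directly, which is equal or better.
- **Against.** β,β-Disubstituted cyclopentenones are poor dienophiles, and quaternary C8 must form in the cycloaddition. The strong Lewis acid may desilylate A5 or divert the reaction to a stepwise Mukaiyama–Michael path. The absolute configuration must be brought in through the C6 centre of A4, which needs its own asymmetric synthesis. C7 arrives at the alcohol oxidation level. Ring A must still be built on C5 and C10.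
- **Comparison.** On structure, it closes one ring and one quaternary centre where the chosen key step closes two rings from an achiral substrate. On mechanism, a thermal or Lewis-acid cycloaddition is simpler than a carbenoid cascade, but on a less willing substrate. On step economy the two plans should come out close: fewer steps on ring D, more on the chiral dienophile and on C7.

**Alternative 3:** epoxide-initiated cation cyclisation for ring A and the oxygen bridge.
- **Cut and key step.** C4–C5 and C10–O are cut. Forward, an alkylaluminium chloride opens the (3S,4S)-epoxide of the epoxy alcohol A7 at C4, the ring B alkene C5=C10 attacks C4, and the C19 hydroxyl traps the C10 cation. The product is the 3β-hydroxy 19,10-ether A8.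
- **In favour.** One step closes ring A and the bridge, sets C4, C5 and C10, and takes the 3β-hydroxyl from an epoxide of known configuration. For the carbon frame of ring A this is more step-economical than the five-step Michael/acylation/aldol sequence of the chosen plan. Quaternary C4 is fixed by ring closure with inversion, which is better than a separate acylation.
- **Against.** A8 is an ether and needs a later oxidation of C19 to the lactone carbonyl. It has no oxygen at C1, and an oxygen placed there beforehand would sit next to the developing C10 cation and disfavour or divert the cyclisation. The 1β-hydroxyl, the distinguishing feature of 29, is therefore not addressed. The C10 cation can also lose H9 or a C1 hydrogen, and the C7 nitrile needs a harsh hydrolysis.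
- **Comparison.** On structure, the alternative still needs a B/C/D tricycle with a C5=C10 alkene, so it complements a core synthesis and does not replace one. On mechanism, a cationic polyene-type closure is less predictable next to the C9 methine than the anionic steps chosen. On step economy it wins for ring A alone but loses once the lactone oxidation and a C1 hydroxylation are added.

Key step: step 8

Assumption: gibberellane numbering is used for every intermediate; the enantiomer of the rhodium catalyst that delivers C8 and C13 as drawn is the one used.

## Steps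

Step 1
Reactants: 1 cyclopentane-1,3-dione
Product: 2 3-chlorocyclopent-2-en-1-one
Conditions: (COCl)2, DMF (cat.), CH2Cl2, 0 °C to rt
Reagents that add atoms: oxalyl chloride (O=C(Cl)C(=O)Cl)
Why: Vilsmeier-type activation of the enol of the vinylogous acid and addition–elimination of chloride gives the β-chloro enone, a standard conversion of cyclic 1,3-diones.

Step 2
Reactants: 3 dimethyl malonate; 4 2-chloro-N-methoxy-N-methylacetamide
Product: 5 dimethyl 2-[2-(methoxy(methyl)amino)-2-oxoethyl]propanedioate
Conditions: NaH, THF, 0 °C; then 4, NaI (cat.), rt (3 in excess)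
Reagents that add atoms: none
Why: SN2 alkylation of sodiomalonate (malonic ester synthesis); the excess of 3 suppresses dialkylation and the N-methoxy-N-methylamide is inert to the soft enolate.

Step 3
Reactants: 5 dimethyl 2-[2-(methoxy(methyl)amino)-2-oxoethyl]propanedioate; 2 3-chlorocyclopent-2-en-1-one
Product: 6 dimethyl 2-[2-(methoxy(methyl)amino)-2-oxoethyl]-2-(3-oxocyclopent-1-en-1-yl)propanedioate
Conditions: NaH, THF, 0 °C to rt
Reagents that add atoms: none
Why: Conjugate addition–elimination (vinylic substitution) of the tertiary malonate anion on the β-chloro enone forms the C6–C8 bond and quaternary C6; the product has no malonate hydrogen left and cannot react further.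

Step 4
Reactants: 6 dimethyl 2-[2-(methoxy(methyl)amino)-2-oxoethyl]-2-(3-oxocyclopent-1-en-1-yl)propanedioate
Product: 7 dimethyl 2-(4-hydroxy-3-oxocyclopent-1-en-1-yl)-2-[2-(methoxy(methyl)amino)-2-oxoethyl]propanedioate (racemic)
Conditions: NaN(SiMe3)2, THF, −78 °C; 2-(phenylsulfonyl)-3-phenyloxaziridine, −78 °C; AcOH quench
Reagents that add atoms: 2-(phenylsulfonyl)-3-phenyloxaziridine (O=S(=O)(N1OC1c1ccccc1)c1ccccc1)
Why: Kinetic deprotonation of the enone at the α′-methylene (C13) and hydroxylation of the sodium enolate by the N-sulfonyloxaziridine (Davis oxidation) install the C13 oxygen; the amide α-hydrogens are far less acidic, and the new centre is racemic and is flattened in the next step.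

Step 5
Reactants: 7 dimethyl 2-(4-hydroxy-3-oxocyclopent-1-en-1-yl)-2-[2-(methoxy(methyl)amino)-2-oxoethyl]propanedioate (racemic)
Product: 8 dimethyl 2-[3,4-bis(tert-butyldimethylsilyloxy)cyclopenta-1,3-dien-1-yl]-2-[2-(methoxy(methyl)amino)-2-oxoethyl]propanedioate
Conditions: TBSOTf (2.3 equiv), Et3N, CH2Cl2, −78 °C to rt
Reagents that add atoms: tert-butyldimethylsilyl triflate (CC(C)(C)[Si](C)(C)OS(=O)(=O)C(F)(F)F)
Why: Silylation of the hydroxyl and soft enolisation of the ketone (silyl triflate/amine) give the enediol bis-silyl ether. With two identical silyl groups the 1,5-hydrogen shift of the cyclopentadiene is degenerate and the isomer with all three substituents on sp2 carbons is the thermodynamic one, so any kinetically formed isomer should converge on 8 at rt.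

Step 6
Reactants: 8 dimethyl 2-[3,4-bis(tert-butyldimethylsilyloxy)cyclopenta-1,3-dien-1-yl]-2-[2-(methoxy(methyl)amino)-2-oxoethyl]propanedioate
Product: 9 dimethyl 2-[3,4-bis(tert-butyldimethylsilyloxy)cyclopenta-1,3-dien-1-yl]-2-(2-oxopent-4-en-1-yl)propanedioate
Conditions: CH2=CHCH2MgBr, THF, −78 °C; AcOH–THF quench, −78 °C
Reagents that add atoms: allylmagnesium bromide (C=CC[Mg]Br)
Why: Weinreb ketone synthesis: the chelated tetrahedral adduct stops at the ketone stage and forms the C9–C10 bond. The dienol ether masks the enone carbonyl from the Grignard reagent, and the two methyl esters on quaternary C6 should be much slower than the amide at −78 °C.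

Step 7
Reactants: 9 dimethyl 2-[3,4-bis(tert-butyldimethylsilyloxy)cyclopenta-1,3-dien-1-yl]-2-(2-oxopent-4-en-1-yl)propanedioate
Product: 11 dimethyl 2-[3,4-bis(tert-butyldimethylsilyloxy)cyclopenta-1,3-dien-1-yl]-2-(3-diazo-2-oxopent-4-en-1-yl)propanedioate, via trifluoroacetyl ketone 10 (not isolated)
Conditions: LiN(SiMe3)2, THF, −78 °C; CF3CO2CH2CF3; AcOH quench; then 4-acetamidobenzenesulfonyl azide, Et3N, H2O (1 equiv), MeCN, 0 °C; used cold at once
Reagents that add atoms: 4-acetamidobenzenesulfonyl azide (CC(=O)Nc1ccc(cc1)S(=O)(=O)N=[N+]=[N-]); 2,2,2-trifluoroethyl trifluoroacetate (FC(F)(F)COC(=O)C(F)(F)F; its atoms stay only in 10)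
Why: Detrifluoroacetylative (Regitz-type) diazo transfer: the doubly activated C9–H of the β,γ-unsaturated ketone is the most acidic site and its enolate is trifluoroacetylated. The resulting 1,3-diketone accepts the diazo group with triethylamine alone, a base too weak to deprotonate the ring CH2 of the cyclopentadiene. The sulfonyl azide chosen is the safer, crystalline one, and 11 is not stored because unsubstituted vinyl diazo compounds cyclise to pyrazoles.

Step 8
Reactants: 11 dimethyl 2-[3,4-bis(tert-butyldimethylsilyloxy)cyclopenta-1,3-dien-1-yl]-2-(3-diazo-2-oxopent-4-en-1-yl)propanedioate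
Product: 13 tricyclic B/C/D enone (C10 ketone; 9(11)-ene; 16-OTBS enol ether; 13-OTBS; C6 gem-diester; C8 and C13 as in 29), via cis-divinylcyclopropane 12 (not isolated)
Conditions: Rh2(PTAD)4 (1 mol %) of the handedness required for 13, hexanes, −40 °C to rt, slow addition of 11
Reagents that add atoms: none
Why: Loss of N2 from 11 at the dirhodium centre gives a donor/acceptor vinylcarbenoid at C9 that adds to C8=C15, the only ring alkene within reach of the three-atom tether, so ring B closes as the cyclopentanone of a bicyclo[3.1.0]hexanone (intramolecular cyclopropanation, five-membered closure onto the proximal alkene carbon C8). Ring fusion puts the C11=C12 vinyl group and the ring D enol ether C16=C13 on the same face of the cyclopropane in 12, which should therefore undergo Cope rearrangement through the only available boat transition state at or below rt: C9–C15 breaks, C12–C13 forms and ring C closes as part of the bicyclo[3.2.1]octadiene. The closest known reaction type is the tandem cyclopropanation/Cope rearrangement (formal [4+3] cycloaddition) of rhodium vinylcarbenoids with dienes, including cyclopentadienes and siloxy dienes, and its tethered variants. C8 is set by the chiral carboxylate ligands, which choose between the enantiotopic faces of C8=C15; C13 follows from C8 because the sigmatropic shift is suprafacial on a bicyclic frame that allows one relative configuration only. The step needs chemoselectivity for C8=C15 over the more electron-rich C13=C16 (secured by the tether and by cold, non-polar conditions that favour the concerted path) and high face selectivity (a phthalimido-carboxylate catalyst of the type that works well with donor/acceptor diazo ketones). The two identical silyl groups make the 1,5-hydrogen shift of the diene degenerate, so no regioisomeric diene can feed the cascade.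

Step 9
Reactants: 13 tricyclic B/C/D enone (16-OTBS enol ether)
Product: 14 16,16-ethylenedioxy tricyclic enone (C10 ketone; 9(11)-ene; 13-OTBS; C6 gem-diester)
Conditions: HOCH2CH2OH, TsOH·H2O (cat.), 4 Å MS, CH2Cl2, 0 °C to rt
Reagents that add atoms: ethylene glycol (OCCO)
Why: Acid-catalysed acetal formation from a silyl enol ether: protonation at C15 gives the C16 oxocarbenium ion directly, which the diol traps, whereas the conjugated C10 carbonyl is not activated. The tertiary alkyl silyl ether at C13 should be stable to catalytic acid.

Step 10
Reactants: 14 16,16-ethylenedioxy tricyclic enone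
Product: 15 16,16-ethylenedioxy 9β-H tricyclic ketone (B/C cis; C10 ketone; 13-OTBS; C6 gem-diester)
Conditions: H2 (1 atm), Pd/C, EtOAc, rt; then NaOMe (cat.), MeOH, rt
Reagents that add atoms: none
Why: Heterogeneous hydrogenation of the only C=C bond, then equilibration through the C10 enolate. The cis-fused hydrindanone (H9 β, on the side of C15) is expected to be the more stable epimer, as for cyclopentanones fused to a six-membered ring beside a quaternary fusion carbon (compare 14β-15-oxo steroids).

Step 11
Reactants: 15 16,16-ethylenedioxy 9β-H tricyclic ketone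
Product: 16 monoester keto ketal (one CO2Me at C6; C6 epimers; C10 ketone; 13-OTBS)
Conditions: LiCl, H2O, DMSO, 150 °C
Reagents that add atoms: none
Why: Krapcho demethoxycarbonylation (SN2 demethylation by chloride, decarboxylation, protonation) removes one of the two equivalent esters under neutral conditions that spare ketal, silyl ether and ketone. The C6 epimer mixture is of no consequence because C6 becomes trigonal in the next step.

Step 12
Reactants: 16 monoester keto ketal
Product: 18 5-en-10-one ester (C5=C6 conjugated to the C10 ketone and the C7 methyl ester; 16-ketal; 13-OTBS), via C10 trimethylsilyl enol ether 17 (not isolated)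
Conditions: LiN(i-Pr)2, THF, −78 °C; TMSCl; then Pd(OAc)2 (10 mol %), O2 (1 atm), DMSO, rt
Reagents that add atoms: chlorotrimethylsilane (C[Si](C)(C)Cl; its atoms stay only in 17)
Why: Kinetic enolisation at the less hindered C5 methylene, then Saegusa–Ito oxidation: the C5 palladium enolate can only lose the hydrogen on C6, which places the double bond at C5=C6. The route avoids selenium reagents.

Step 13
Reactants: 18 5-en-10-one ester
Product: 20 10α-propanoyloxy-10β-vinyl 5-ene ester (16-ketal; 13-OTBS), via 10β-vinyl carbinol 19 (not isolated)
Conditions: CeCl3, CH2=CHMgBr, THF, −78 °C; then (EtCO)2O, DMAP, −78 °C to rt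
Reagents that add atoms: vinylmagnesium bromide (C=C[Mg]Br); propanoic anhydride (CCC(=O)OC(=O)CC)
Why: Organocerium 1,2-addition (low basicity, no conjugate addition) to the C10 ketone from the β-face, away from ring C that is cis-fused on the α-face, sets C10 with oxygen α and C1 β. The alkoxide is acylated in the same flask before the bis-allylic alcohol can ionise.

Step 14
Reactants: 20 10α-propanoyloxy-10β-vinyl 5-ene ester
Product: 21 19,10-lactone (C4–C5 bond; H5 β; 6β-CO2Me; C4 methyl as epimer mixture; 10β-vinyl; 16-ketal; 13-OTBS)
Conditions: LiN(i-Pr)2, THF, −78 to −20 °C; then MeOH, NaOMe (cat.), 0 °C to rt; dil. HCl work-up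
Reagents that add atoms: none
Why: Intramolecular Michael addition (5-exo-trig) of the propanoate enolate to C5 of the enoate: the tether through the α-oxygen on C10 forces bond formation on the α-face, giving the cis-fused γ-lactone and H5 β. Methoxide then equilibrates C6 to the ester trans to C4 (6β); C4 is left as a mixture because it is re-enolised in the next step.

Step 15
Reactants: 21 19,10-lactone
Product: 22 4-acetyl lactone (C3 ketone and C2 methyl on C4; C18 methyl cis to C6; 10β-vinyl)
Conditions: LiN(i-Pr)2, THF, −78 °C; MeC(O)N(OMe)Me, −78 to 0 °C; pH 4 work-up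
Reagents that add atoms: N-methoxy-N-methylacetamide (CON(C)C(C)=O)
Why: Claisen-type C-acylation of the lactone enolate (the lactone α-hydrogen is more acidic than the hindered ester hydrogen at C6) by the N-methoxy-N-methylamide, whose stable tetrahedral adduct prevents retro-Claisen cleavage. The electrophile enters on the convex face of the cis-bicyclic lactone, anti to C6, which puts C3 on the side of C1 and the methyl (C18) on the side of C6 as quaternary C4 requires.

Step 16
Reactants: 22 4-acetyl lactone
Product: 23 10β-formyl 4-acetyl lactone (C1 aldehyde)
Conditions: O3, CH2Cl2–MeOH, −78 °C; then PPh3, −78 °C to rt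
Reagents that add atoms: ozone ([O-][O+]=O)
Why: Ozonolysis of the only alkene with reductive work-up gives the non-enolisable α-acyloxy aldehyde; ketal, silyl ether and the quaternary β-keto lactone are inert to ozone at −78 °C.

Step 17
Reactants: 23 10β-formyl 4-acetyl lactone
Product: 25 1β,3β-diol (ring A closed; 19,10-lactone; C7 methyl ester; 16-ketal; 13-OTBS), via 1β-hydroxy 3-ketone 24 (not isolated)
Conditions: LiN(SiMe3)2, THF, −78 °C; then K[HB(s-Bu)3], −78 °C; AcOH quench
Reagents that add atoms: none
Why: Intramolecular aldol addition of the kinetic methyl ketone enolate (C2) to the C1 aldehyde closes ring A. The aldehyde oxygen is expected anti to the C10–O bond (dipole minimisation, Cornforth-type) and hence axial β. The cold aldolate is reduced in the same flask by the bulky borohydride, which should attack C3 equatorially (the β-axial side is shielded by the 1β-oxygen and H5) to give the axial 3β-alcohol before retro-aldol or dehydration can set in.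

Step 18
Reactants: 25 1β,3β-diol 16-ketal
Product: 26 17-nor-16-ketone (1β,3β-diol; 13-OTBS; C7 methyl ester)
Conditions: 1 M HCl, THF, rt
Reagents that add atoms: water (O)
Why: Acid hydrolysis of the dioxolane; the β-hydroxy lactone and the diol are stable to dilute acid, the tertiary bridgehead silyl ether should hydrolyse much more slowly than the ketal, and no acid-labile allylic alcohol is present yet.

Step 19
Reactants: 26 17-nor-16-ketone
Product: 27 GA55 methyl ester 13-TBS ether
Conditions: Zn, CH2Br2, TiCl4, THF–CH2Cl2, 0 °C to rt
Reagents that add atoms: dibromomethane (BrCBr)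
Why: Takai–Lombardo methylenation: the zinc/titanium methylene reagent is non-basic and selective for ketones over esters and lactones, so neither the base-labile 3β-hydroxy lactone nor the α-silyloxy ketone is endangered; excess reagent covers the two free hydroxyls.

Step 20
Reactants: 27 GA55 methyl ester 13-TBS ether
Product: 28 GA55 methyl ester
Conditions: n-Bu4NF, AcOH, THF, 40 °C
Reagents that add atoms: none
Why: Fluoride cleavage of the tertiary silyl ether, buffered with acetic acid so that the medium is neither basic enough for retro-aldol at C3 nor acidic enough to rearrange the allylic tertiary alcohol.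

Step 21
Reactants: 28 GA55 methyl ester
Product: 29 GA55
Conditions: NaSEt, DMF, 60 °C; then dil. HCl to pH 3, 0 °C
Reagents that add atoms: none
Why: SN2 demethylation of the hindered methyl ester by thiolate (alkyl–oxygen cleavage) avoids the hydroxide conditions that epimerise C3 by retro-aldol and needs no carcinogenic phosphoramide cosolvent. The lactone cannot be cleaved at its tertiary alkyl carbon, and brief cold acidification frees the acid.

## Compound list

1 | cyclopentane-1,3-dione | O=C1CCC(=O)C1 | starting material
2 | 3-chlorocyclopent-2-en-1-one | O=C1CCC(Cl)=C1 | intermediate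
3 | dimethyl malonate | COC(=O)CC(=O)OC | starting material
4 | 2-chloro-N-methoxy-N-methylacetamide | CON(C)C(=O)CCl | starting material
5 | dimethyl 2-[2-(methoxy(methyl)amino)-2-oxoethyl]propanedioate | CON(C)C(=O)CC(C(=O)OC)C(=O)OC | intermediate
6 | dimethyl 2-[2-(methoxy(methyl)amino)-2-oxoethyl]-2-(3-oxocyclopent-1-en-1-yl)propanedioate | CON(C)C(=O)CC(C(=O)OC)(C(=O)OC)C1=CC(=O)CC1 | intermediate
7 | dimethyl 2-(4-hydroxy-3-oxocyclopent-1-en-1-yl)-2-[2-(methoxy(methyl)amino)-2-oxoethyl]propanedioate, racemic | CON(C)C(=O)CC(C(=O)OC)(C(=O)OC)C1=CC(=O)C(O)C1 | intermediate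
8 | dimethyl 2-[3,4-bis(tert-butyldimethylsilyloxy)cyclopenta-1,3-dien-1-yl]-2-[2-(methoxy(methyl)amino)-2-oxoethyl]propanedioate | CON(C)C(=O)CC(C(=O)OC)(C(=O)OC)C1=CC(O[Si](C)(C)C(C)(C)C)=C(O[Si](C)(C)C(C)(C)C)C1 | intermediate
9 | dimethyl 2-[3,4-bis(tert-butyldimethylsilyloxy)cyclopenta-1,3-dien-1-yl]-2-(2-oxopent-4-en-1-yl)propanedioate | C=CCC(=O)CC(C(=O)OC)(C(=O)OC)C1=CC(O[Si](C)(C)C(C)(C)C)=C(O[Si](C)(C)C(C)(C)C)C1 | intermediate
10 | dimethyl 2-[3,4-bis(tert-butyldimethylsilyloxy)cyclopenta-1,3-dien-1-yl]-2-[2-oxo-3-(trifluoroacetyl)pent-4-en-1-yl]propanedioate | C=CC(C(=O)C(F)(F)F)C(=O)CC(C(=O)OC)(C(=O)OC)C1=CC(O[Si](C)(C)C(C)(C)C)=C(O[Si](C)(C)C(C)(C)C)C1 | intermediate (not isolated)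
11 | dimethyl 2-[3,4-bis(tert-butyldimethylsilyloxy)cyclopenta-1,3-dien-1-yl]-2-(3-diazo-2-oxopent-4-en-1-yl)propanedioate, the key-step precursor | C=CC(=[N+]=[N-])C(=O)CC(C(=O)OC)(C(=O)OC)C1=CC(O[Si](C)(C)C(C)(C)C)=C(O[Si](C)(C)C(C)(C)C)C1 | intermediate
12 | cis-divinylcyclopropane: cyclopropane C8/C9/C15 fused to the ring B cyclopentanone (C10 ketone, C6 gem-diester) and to the 13,16-bis(silyloxy)cyclopentene of ring D; vinyl on C9 cis to ring D | C=C[C@@]12C(=O)CC(C(=O)OC)(C(=O)OC)[C@@]13CC(O[Si](C)(C)C(C)(C)C)=C(O[Si](C)(C)C(C)(C)C)[C@@H]23 | intermediate (not isolated)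
13 | tricyclic B/C/D enone: ring B cyclopentanone (C10 ketone, C6 gem-dimethyl ester) fused at C8–C9 to the bicyclo[3.2.1]octadiene; 9(11)-ene; 16-OTBS enol ether (15-ene); bridgehead 13-OTBS; C8 and C13 as in 29 | CC(C)(C)[Si](C)(C)OC1=C[C@]23C[C@@]1(O[Si](C)(C)C(C)(C)C)CC=C2C(=O)CC3(C(=O)OC)C(=O)OC | intermediate
14 | as 13, with C16 as the ethylene ketal (spiro-1,3-dioxolane) | O1CCOC12C[C@]34C[C@@]2(O[Si](C)(C)C(C)(C)C)CC=C3C(=O)CC4(C(=O)OC)C(=O)OC | intermediate
15 | as 14, with C9–C11 saturated and H9 β (B/C cis) | O1CCOC12C[C@]34C[C@@]2(O[Si](C)(C)C(C)(C)C)CC[C@H]3C(=O)CC4(C(=O)OC)C(=O)OC | intermediate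
16 | as 15, with a single methyl ester at C6 (mixture of C6 epimers) | O1CCOC12C[C@]34C[C@@]2(O[Si](C)(C)C(C)(C)C)CC[C@H]3C(=O)CC4C(=O)OC | intermediate
17 | C10 trimethylsilyl enol ether of 16 (C5=C10) | O1CCOC12C[C@]34C[C@@]2(O[Si](C)(C)C(C)(C)C)CC[C@H]3C(O[Si](C)(C)C)=CC4C(=O)OC | intermediate (not isolated)
18 | 5-en-10-one: C5=C6 conjugated to the C10 ketone and the C7 methyl ester; 9β-H; 16-ketal; 13-OTBS | O1CCOC12C[C@]34C[C@@]2(O[Si](C)(C)C(C)(C)C)CC[C@H]3C(=O)C=C4C(=O)OC | intermediate
19 | 10α-hydroxy-10β-vinyl 5-ene ester | O1CCOC12C[C@]34C[C@@]2(O[Si](C)(C)C(C)(C)C)CC[C@H]3[C@](O)(C=C)C=C4C(=O)OC | intermediate (not isolated)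
20 | 10α-propanoyloxy-10β-vinyl 5-ene ester | O1CCOC12C[C@]34C[C@@]2(O[Si](C)(C)C(C)(C)C)CC[C@H]3[C@](OC(=O)CC)(C=C)C=C4C(=O)OC | intermediate
21 | 19,10-lactone: C4–C5 bond formed, H5 β, 6β-CO2Me, 4-methyl as epimer mixture, 10β-vinyl | O1CCOC12C[C@]34C[C@@]2(O[Si](C)(C)C(C)(C)C)CC[C@H]3[C@@]5(C=C)OC(=O)C(C)[C@H]5[C@@H]4C(=O)OC | intermediate
22 | 4-acetyl lactone: quaternary C4 with acetyl (C3, C2) on the face of C1 and methyl (C18) on the face of C6 | O1CCOC12C[C@]34C[C@@]2(O[Si](C)(C)C(C)(C)C)CC[C@H]3[C@@]5(C=C)OC(=O)[C@](C)(C(C)=O)[C@H]5[C@@H]4C(=O)OC | intermediate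
23 | 10β-formyl 4-acetyl lactone (C1 aldehyde) | O1CCOC12C[C@]34C[C@@]2(O[Si](C)(C)C(C)(C)C)CC[C@H]3[C@@]5(C=O)OC(=O)[C@](C)(C(C)=O)[C@H]5[C@@H]4C(=O)OC | intermediate
24 | 1β-hydroxy 3-ketone: ring A closed, 19,10-lactone, C7 methyl ester, 16-ketal, 13-OTBS | O1CCOC12C[C@]34C[C@@]2(O[Si](C)(C)C(C)(C)C)CC[C@H]3[C@@]56OC(=O)[C@@](C)([C@H]5[C@@H]4C(=O)OC)C(=O)C[C@H]6O | intermediate (not isolated)
25 | 1β,3β-diol: as 24 with 3β-OH | O1CCOC12C[C@]34C[C@@]2(O[Si](C)(C)C(C)(C)C)CC[C@H]3[C@@]56OC(=O)[C@@](C)([C@H]5[C@@H]4C(=O)OC)[C@@H](O)C[C@H]6O | intermediate
26 | 17-nor-16-ketone of GA55 methyl ester 13-TBS ether | O=C1C[C@]23C[C@@]1(O[Si](C)(C)C(C)(C)C)CC[C@H]2[C@@]45OC(=O)[C@@](C)([C@H]4[C@@H]3C(=O)OC)[C@@H](O)C[C@H]5O | intermediate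
27 | GA55 methyl ester 13-TBS ether | C=C1C[C@]23C[C@@]1(O[Si](C)(C)C(C)(C)C)CC[C@H]2[C@@]45OC(=O)[C@@](C)([C@H]4[C@@H]3C(=O)OC)[C@@H](O)C[C@H]5O | intermediate
28 | GA55 methyl ester | C=C1C[C@]23C[C@@]1(O)CC[C@H]2[C@@]45OC(=O)[C@@](C)([C@H]4[C@@H]3C(=O)OC)[C@@H](O)C[C@H]5O | intermediate
29 | GA55 | C=C1C[C@]23C[C@@]1(O)CC[C@H]2[C@@]12OC(=O)[C@@](C)([C@H]1[C@@H]3C(=O)O)[C@@H](O)C[C@H]2O | target

## Step count and least certain steps

Total: 21 steps. Longest linear sequence: 20 steps (1 → 2 → 6 → … → 29; the branch 3 + 4 → 5 joins at step 3 and is of the same length).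

**Step 8 (key step).** The most likely failure is insufficient discrimination between the two faces of C8=C15, because a ketone acceptor holds the carbenoid less rigidly than an ester, together with partial capture of the carbenoid at the more electron-rich C13=C16 bond. Both lower the amount of enantiopure 13. The fallback sets out from 11 and returns at 13. The cascade is run with achiral Rh2(OAc)4, which should give the racemic tricyclic enone F1. F1 is then resolved kinetically by catalytic asymmetric conjugate reduction (Cu(OAc)2, one enantiomer of DTBM-SEGPHOS, polymethylhydrosiloxane, t-BuOH, toluene, stopped near half conversion). The unwanted antipode should be consumed as the saturated ketone of the mirror-image series F2, and 13 recovered at the cost of half the material.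

**Step 7.** The most likely failure is migration of the β,γ-double bond into conjugation with C10 during enolisation or acylation, and slow electrocyclisation of the unsubstituted vinyl diazo ketone to a pyrazole during the transfer. The fallback sets out from 8 and returns at 11. MeMgBr converts the amide into the methyl ketone F3. Detrifluoroacetylative diazo transfer on the methyl group gives the diazomethyl ketone F4. DBU-catalysed aldol-type addition of F4 to acetaldehyde gives the storable β-hydroxy-α-diazo ketone F5. Dehydration of F5 with POCl3/Et3N at 0 °C then releases 11 just before use, so the vinyl diazo unit never meets a strong base or an azide.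

**Step 9.** The most likely failure is hydrolysis to the hindered 16-ketone by adventitious water, which then resists ketalisation beside the bridgehead silyl ether, or an acid-induced 1,2-shift at the α-silyloxy oxocarbenium stage. The fallback sets out from 13 and returns at 14. Buffered fluoride (n-Bu4NF/AcOH, −20 °C) cleaves only the enol silyl ether to give the 16-ketone F6. F6 is ketalised under aprotic conditions with 1,2-bis(trimethylsilyloxy)ethane and catalytic TMSOTf at −78 °C (Noyori ketalisation), where a saturated ketone reacts much faster than the conjugated C10 ketone.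

**Step 13.** The most likely failure is incomplete acylation of the hindered tertiary alkoxide, which leaves the acid-sensitive bis-allylic alcohol, or attack of the organometallic on the doubly activated C5=C6 bond. The fallback sets out from 18 and returns at 21. The addition is worked up to isolate 19, which is acylated with the more reactive 2-bromopropanoyl bromide (pyridine, DMAP, 0 °C) to the α-bromo ester F7. SmI2 (THF, −78 °C) then forms the samarium enolate under neutral conditions; it should undergo the same 5-exo conjugate addition to C5 and, after the methoxide equilibration, give 21.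

**Step 15.** The most likely failure is competing deprotonation at C6, or O-acylation and low conversion of the tetrasubstituted lactone enolate. The fallback sets out from 21 and returns at 22. The enolate is trapped with acetaldehyde (aldol addition, same facial preference) to give the 1-hydroxyethyl lactone F8, which is oxidised with Dess–Martin periodinane to 22.

**Step 17.** The most likely failure is poor control of the C1 configuration in the ring-closing aldol, or β-elimination of the aldolate to the 1-en-3-one before reduction. The fallback sets out from 23 and returns at 25. Ring A is closed deliberately by aldol condensation (pyrrolidine, AcOH, toluene, 60 °C) to the 1-en-3-one F9. Copper-catalysed conjugate borylation (B2pin2, CuCl, NaOt-Bu, a bisphosphine, MeOH) should add boron to C1 from the β-face, anti to the lactone bridge, giving the 1β-boryl ketone F10. Oxidation with retention (NaBO3) gives 24, now isolated, and reduction with K[HB(s-Bu)3] as in the main route returns 25.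

## Further compounds

F1 | step 8 | racemic tricyclic B/C/D enone (racemate of 13) | CC(C)(C)[Si](C)(C)OC1=CC23CC1(O[Si](C)(C)C(C)(C)C)CC=C2C(=O)CC3(C(=O)OC)C(=O)OC
F2 | step 8 | saturated 9-H cis ketone of the mirror-image series (enantiomer of the 9(11)-dihydro derivative of 13) | CC(C)(C)[Si](C)(C)OC1=C[C@@]23C[C@]1(O[Si](C)(C)C(C)(C)C)CC[C@@H]2C(=O)CC3(C(=O)OC)C(=O)OC
F3 | step 7 | dimethyl 2-[3,4-bis(tert-butyldimethylsilyloxy)cyclopenta-1,3-dien-1-yl]-2-(2-oxopropyl)propanedioate | CC(=O)CC(C(=O)OC)(C(=O)OC)C1=CC(O[Si](C)(C)C(C)(C)C)=C(O[Si](C)(C)C(C)(C)C)C1
F4 | step 7 | dimethyl 2-[3,4-bis(tert-butyldimethylsilyloxy)cyclopenta-1,3-dien-1-yl]-2-(3-diazo-2-oxopropyl)propanedioate | [N-]=[N+]=CC(=O)CC(C(=O)OC)(C(=O)OC)C1=CC(O[Si](C)(C)C(C)(C)C)=C(O[Si](C)(C)C(C)(C)C)C1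
F5 | step 7 | dimethyl 2-[3,4-bis(tert-butyldimethylsilyloxy)cyclopenta-1,3-dien-1-yl]-2-(3-diazo-4-hydroxy-2-oxopentyl)propanedioate, racemic | CC(O)C(=[N+]=[N-])C(=O)CC(C(=O)OC)(C(=O)OC)C1=CC(O[Si](C)(C)C(C)(C)C)=C(O[Si](C)(C)C(C)(C)C)C1
F6 | step 9 | tricyclic 10,16-diketone: 16-ketone of 13 with the 9(11)-en-10-one and 13-OTBS kept | O=C1C[C@]23C[C@@]1(O[Si](C)(C)C(C)(C)C)CC=C2C(=O)CC3(C(=O)OC)C(=O)OC
F7 | step 13 | 10α-(2-bromopropanoyloxy)-10β-vinyl 5-ene ester (epimers at the bromo carbon) | O1CCOC12C[C@]34C[C@@]2(O[Si](C)(C)C(C)(C)C)CC[C@H]3[C@](OC(=O)C(C)Br)(C=C)C=C4C(=O)OC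
F8 | step 15 | 4-(1-hydroxyethyl) lactone (epimers at the carbinol carbon) | O1CCOC12C[C@]34C[C@@]2(O[Si](C)(C)C(C)(C)C)CC[C@H]3[C@@]5(C=C)OC(=O)[C@](C)(C(C)O)[C@H]5[C@@H]4C(=O)OC
F9 | step 17 | 1-en-3-one: ring A closed, 19,10-lactone, C7 methyl ester, 16-ketal, 13-OTBS | O1CCOC12C[C@]34C[C@@]2(O[Si](C)(C)C(C)(C)C)CC[C@H]3[C@@]56OC(=O)[C@@](C)([C@H]5[C@@H]4C(=O)OC)C(=O)C=C6
F10 | step 17 | 1β-(pinacolboryl) 3-ketone | O1CCOC12C[C@]34C[C@@]2(O[Si](C)(C)C(C)(C)C)CC[C@H]3[C@@]56OC(=O)[C@@](C)([C@H]5[C@@H]4C(=O)OC)C(=O)C[C@H]6B7OC(C)(C)C(C)(C)O7
A1 | alternative 1 | steviol | C=C1C[C@]23C[C@@]1(O)CC[C@H]2[C@]1(C)CCC[C@@](C)(C(=O)O)[C@H]1CC3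
A2 | alternative 1 | ring B diazo ketone: six-membered ring B, diazo on C6, ketone C7, 19,10-lactone, 1β,3β-bis(TBS) ether, 13-ol, 16-ene | C=C1C[C@]23C[C@@]1(O)CC[C@H]2[C@@]12OC(=O)[C@@](C)([C@H]1C(=[N+]=[N-])C3=O)[C@@H](O[Si](C)(C)C(C)(C)C)C[C@H]2O[Si](C)(C)C(C)(C)C
A3 | alternative 1 | GA55 1,3-bis(tert-butyldimethylsilyl) ether | C=C1C[C@]23C[C@@]1(O)CC[C@H]2[C@@]12OC(=O)[C@@](C)([C@H]1[C@@H]3C(=O)O)[C@@H](O[Si](C)(C)C(C)(C)C)C[C@H]2O[Si](C)(C)C(C)(C)C
A4 | alternative 2 | 4-[(tert-butyldimethylsilyloxy)methyl]-3-(prop-2-yn-1-yl)cyclopent-2-en-1-one, one enantiomer | O=C1C=C(CC#C)[C@@H](CO[Si](C)(C)C(C)(C)C)C1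
A5 | alternative 2 | 2-(trimethylsilyloxy)buta-1,3-diene | C=CC(=C)O[Si](C)(C)C
A6 | alternative 2 | cis-hydrindanone silyl enol ether (rings B and C, C10 ketone, C13 enol ether, C8 propargyl) | C#CC[C@]23CC(O[Si](C)(C)C)=CC[C@H]2C(=O)C[C@@H]3CO[Si](C)(C)C(C)(C)C
A7 | alternative 3 | (3S,4S)-epoxy alcohol on the B/C/D tricycle with the C5=C10 alkene (C7 nitrile, C16 ketone, 13-OTBS) | O=C1C[C@]23C[C@@]1(O[Si](C)(C)C(C)(C)C)CC[C@H]2C(CC[C@@H]4O[C@@]4(C)CO)=C[C@@H]3C#N
A8 | alternative 3 | 3β-hydroxy 19,10-ether, 1-deoxy (C7 nitrile, C16 ketone, 13-OTBS) | O=C1C[C@]23C[C@@]1(O[Si](C)(C)C(C)(C)C)CC[C@H]2[C@@]12OC[C@@](C)([C@H]1[C@@H]3C#N)[C@@H](O)CC2
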